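## Retrosynthetic overview

1. The strategy rests on ring A (C1 = CH2 bridge to ring B, C2–OH, C3–CH3, C4–OCH3, C5–butyryl, C6–OH). Its only methylated oxygen sits at C4, between the C-methyl and the acyl carbon, so each ring A oxygen is given its own origin: C6–O from a ketene carbonyl, C2–O from a silyl ynol ether, C4–OCH3 from a cyclobutenone enol ether.
2. Last disconnections: the three butyryl groups (ring A C5 and the single free CH of rings B and C) go back to a tribromide of the fully benzylated trimer, each site taking up one molecule of butanal; hydrogenolysis of seven benzyl ethers is the final step.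
3. Key disconnection: ring A is opened to a triisopropylsiloxyalkyne carrying the ring B–ring C diarylmethane and 3-methoxy-2-methylcyclobutenone (bonds C6–C1 and C2–C3, then C5–C6 by 6π closure).
4. The siloxyalkyne comes from a ring B bromide (propargylation, desilylation, acetylide oxidation and O-silylation). The bromide comes from dibromo-tribenzyloxybenzene and the ring C aldehyde (aryllithium addition, ionic deoxygenation). The second bromine reserves the ring B carbon for the alkyne arm, so the free CH of ring C never competes.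
5. Ring order: rings C and B are bought as 2-methylphloroglucinol and phloroglucinol; ring A is built last. The target has no stereocentre.

Key step: step 12

Assumption: 1-methoxyprop-1-yne is taken as a purchasable reagent, and ketene is generated from acetone in a ketene lamp and led directly into the reaction flask.

## Route

Step 1
Reactants: 1 2-methylbenzene-1,3,5-triol
Product: 3 2,4,6-trihydroxy-3-methylbenzaldehyde, via iminium chloride 2 (not isolated)
Conditions: POCl3, DMF, EtOAc, 0 °C → rt; then H2O, 60 °C
Reagents that add atoms: N,N-dimethylformamide CN(C)C=O; water O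
Why: Vilsmeier–Haack formylation, in which the chloroiminium ion attacks one of the two equivalent, triply activated ring CH positions and the precipitating iminium salt resists a second formylation before it is hydrolysed.

Step 2
Reactants: 3 2,4,6-trihydroxy-3-methylbenzaldehyde
Product: 4 4,6-bis(benzyloxy)-2-hydroxy-3-methylbenzaldehyde
Conditions: BnBr (2.1 equiv), K2CO3, acetone, reflux
Reagents that add atoms: benzyl bromide BrCc1ccccc1
Why: Regioselective Williamson etherification, in which the para hydroxyl and the less hindered ortho hydroxyl should react while the hydroxyl between the formyl group and the C-methyl stays hydrogen-bonded to the carbonyl.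

Step 3
Reactants: 4 4,6-bis(benzyloxy)-2-hydroxy-3-methylbenzaldehyde
Product: 5 4,6-bis(benzyloxy)-2-methoxy-3-methylbenzaldehyde
Conditions: MeI, K2CO3, DMF, 60 °C
Reagents that add atoms: iodomethane CI
Why: Williamson methylation of the remaining chelated phenol under forcing conditions places the ring C methoxy between the C-methyl and the future bridge carbon.

Step 4
Reactants: 6 benzene-1,3,5-triol
Product: 7 1,3,5-tris(benzyloxy)benzene
Conditions: BnBr (3.3 equiv), K2CO3, DMF, rt
Reagents that add atoms: benzyl bromide BrCc1ccccc1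
Why: Threefold Williamson etherification, for which the polar aprotic medium favours O- over C-benzylation of the phloroglucinol anion.

Step 5
Reactants: 7 1,3,5-tris(benzyloxy)benzene
Product: 8 2,4-dibromo-1,3,5-tris(benzyloxy)benzene
Conditions: NBS (2.0 equiv), CH2Cl2, –20 → 0 °C
Reagents that add atoms: N-bromosuccinimide O=C1CCC(=O)N1Br
Why: Electrophilic aromatic bromination, in which each bromine slightly deactivates the ring so that two equivalents stop at the dibromide and leave one ring B CH.

Step 6
Reactants: 8 2,4-dibromo-1,3,5-tris(benzyloxy)benzene; 5 4,6-bis(benzyloxy)-2-methoxy-3-methylbenzaldehyde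
Product: 10 racemic diarylmethanol joining bromo ring B to ring C, via monolithiated dibromide 9 (not isolated)
Conditions: n-BuLi (1.0 equiv), THF, –78 °C; then 5, –78 → –20 °C; H2O
Reagents that add atoms: none
Why: Bromine–lithium exchange of one C–Br bond (the aryl anion resists a second exchange) followed by 1,2-addition to the non-enolisable aldehyde; the carbinol centre forms racemic and is removed in step 7.

Step 7
Reactants: 10 racemic diarylmethanol
Product: 11 ring B–ring C diarylmethane bromide
Conditions: Et3SiH, CF3CO2H, CH2Cl2, –20 → 0 °C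
Reagents that add atoms: none
Why: Ionic hydrogenation, in which acid ionises the doubly donor-stabilised diarylmethanol and the silane delivers hydride, while the aryl bromide and the benzyl ethers should survive the short exposure at low temperature.

Step 8
Reactants: 11 ring B–ring C diarylmethane bromide; 12 3-bromo-1-(trimethylsilyl)prop-1-yne
Product: 15 trimethylsilyl-capped propargyl arene, via aryllithium 13 (not isolated), via arylmagnesium bromide 14 (not isolated)
Conditions: t-BuLi (2.0 equiv), THF, –78 °C; MgBr2·OEt2; CuI (10 mol %), 12, –40 → 0 °C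
Reagents that add atoms: none
Why: Bromine–lithium exchange outruns ring or benzylic deprotonation at –78 °C, and copper-catalysed SN2 coupling of the aryl Grignard reagent with the silyl-capped propargyl bromide should give the propargyl rather than the allenyl arene because the SiMe3 group shields the γ-carbon.

Step 9
Reactants: 15 trimethylsilyl-capped propargyl arene
Product: 16 terminal alkyne (3-arylprop-1-yne)
Conditions: K2CO3 (cat.), MeOH/THF, 0 °C → rt
Reagents that add atoms: none
Why: Base-catalysed methanolysis of the alkynyl C–Si bond, in which the electron-rich aryl group keeps the ArCH2 protons weakly acidic so that isomerisation to the allene is not expected at this temperature.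

Step 10
Reactants: 16 terminal alkyne
Product: 19 triisopropylsiloxyalkyne on the ring B–ring C diarylmethane, via lithium acetylide 17 (not isolated), via lithium ynolate 18 (not isolated)
Conditions: n-BuLi (1.0 equiv), THF, –78 °C; t-BuOOLi (from t-BuOOH and LiN(SiMe3)2), –78 → 0 °C; i-Pr3SiOTf, –78 °C
Reagents that add atoms: tert-butyl hydroperoxide CC(C)(C)OO; triisopropylsilyl trifluoromethanesulfonate CC(C)[Si](OS(=O)(=O)C(F)(F)F)(C(C)C)C(C)C
Why: Oxidation of a lithium acetylide by lithium tert-butyl peroxide gives the lithium ynolate, which the bulky silyl triflate traps on oxygen to give the silyl ynol ether.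

Step 11
Reactants: 20 acetone; 21 1-methoxyprop-1-yne
Product: 23 3-methoxy-2-methylcyclobut-2-en-1-one, via ketene 22 (not isolated)
Conditions: 20 pyrolysed at 700 °C (ketene lamp); gas stream passed into 21, CH2Cl2, 0 °C → rt
Reagents that add atoms: none
Why: [2+2] cycloaddition of ketene with an alkoxyalkyne, the standard entry to 3-alkoxycyclobutenones, in which the nucleophilic methyl-bearing alkyne carbon bonds to the ketene carbonyl carbon and so places methyl at C2 and methoxy at C3.

Step 12
Reactants: 19 triisopropylsiloxyalkyne on the ring B–ring C diarylmethane; 23 3-methoxy-2-methylcyclobut-2-en-1-one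
Product: 28 trimer skeleton whose ring A has C6–OH free and C2–OSi(i-Pr)3 and C4–OCH3 and C5–H, via vinylketene 24 (not isolated), via vinylcyclobutenone 25 (not isolated), via dienylketene 26 (not isolated), via cyclohexadienone 27 (not isolated)
Conditions: 23 (1.5 equiv, added in portions), toluene, 80 → 110 °C
Reagents that add atoms: none
Why: Danheiser benzannulation of a cyclobutenone with a trialkylsiloxyalkyne (the closest known reaction type; a 3-alkoxycyclobutenone is the less usual partner): thermal 4π electrocyclic opening of 23 gives vinylketene 24, whose electrophilic ketene carbon is attacked by the carbon of ynol ether 19 that bears the CH2 arm, so that the [2+2] cycloaddition gives 25 with the new bonds C6–C1 and C2–C3. A second 4π opening turns 25 into dienylketene 26, and ring A closes by thermal disrotatory 6π electrocyclisation (bond C5–C6) to cyclohexadienone 27, which tautomerises to phenol 28. No stereocentre results, because the quaternary carbon of 25 ends as aromatic C3. The selectivity needed is the regiochemistry of the [2+2] step, and the polarisation of the siloxyalkyne secures it, which puts the bridge-bearing carbon C1 between the ketene-derived C6–OH and the silyloxy carbon C2 and leaves the cyclobutenone methoxy at C4 next to the C-methyl. The unsubstituted CH2 of 23 becomes C5–H, the one open position of ring A, and 23 is used in excess because 19 is the valuable partner.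

Step 13
Reactants: 28 ring A phenol silyl ether
Product: 30 heptabenzyl ether of the trimer skeleton, via ring A resorcinol 29 (not isolated)
Conditions: Bu4NF, THF, 0 °C; then BnBr, K2CO3, DMF, 50 °C
Reagents that add atoms: benzyl bromide BrCc1ccccc1
Why: Fluoride cleavage of the aryl silyl ether followed by Williamson benzylation of both ring A phenols in the same flask, so that all seven phenolic oxygens carry the same hydrogenolysable group.

Step 14
Reactants: 30 heptabenzyl ether
Product: 31 tribromide (one bromine on each ring)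
Conditions: NBS (3.0 equiv), CH2Cl2, –20 → 0 °C, dark
Reagents that add atoms: N-bromosuccinimide O=C1CCC(=O)N1Br
Why: Electrophilic aromatic bromination at the single unsubstituted position of each ring, which is activated by three alkoxy groups and is the only nuclear CH left on rings A, B and C.

Step 15
Reactants: 31 tribromide
Product: 33 tris(1-hydroxybutyl) heptabenzyl ether as a mixture of diastereomers, via trilithio arene 32 (not isolated)
Conditions: t-BuLi (6.3 equiv), THF, –78 °C; butanal (4.5 equiv), –78 → 0 °C; H2O
Reagents that add atoms: butanal CCCC=O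
Why: Threefold irreversible bromine–lithium exchange (two equivalents of t-BuLi per bromine) gives three 2,6-dialkoxyaryllithium sites, each of which takes up one molecule of butanal by 1,2-addition; the three carbinol centres form without control and are removed in step 16.

Step 16
Reactants: 33 tris(1-hydroxybutyl) heptabenzyl ether
Product: 34 tributyryl heptabenzyl ether
Conditions: Dess–Martin periodinane, pyridine, CH2Cl2, 0 °C → rt
Reagents that add atoms: none
Why: Dess–Martin oxidation of the three benzylic alcohols under buffered conditions that spare the acid-labile diarylmethane bridges and the benzyl ethers.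

Step 17
Reactants: 34 tributyryl heptabenzyl ether
Product: 35 CNP0171986.0 (target)
Conditions: H2 (1 atm), 10% Pd/C, EtOAc/MeOH, rt
Reagents that add atoms: none
Why: Hydrogenolysis of the seven benzyl ethers over palladium on carbon, under which the 2,6-dioxygenated aryl ketones and the diarylmethane C–C bonds should not be reduced.

## Compound list

1 | 2-methylbenzene-1,3,5-triol | Cc1c(O)cc(O)cc1O | starting material
2 | dimethyl(2,4,6-trihydroxy-3-methylbenzylidene)ammonium chloride (formed in the flask) | C[N+](C)=Cc1c(O)cc(O)c(C)c1O.[Cl-] | intermediate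
3 | 2,4,6-trihydroxy-3-methylbenzaldehyde | O=Cc1c(O)cc(O)c(C)c1O | intermediate
4 | 4,6-bis(benzyloxy)-2-hydroxy-3-methylbenzaldehyde | O=Cc1c(O)c(C)c(OCc2ccccc2)cc1OCc1ccccc1 | intermediate
5 | 4,6-bis(benzyloxy)-2-methoxy-3-methylbenzaldehyde (ring C aldehyde) | O=Cc1c(OC)c(C)c(OCc2ccccc2)cc1OCc1ccccc1 | intermediate
6 | benzene-1,3,5-triol | Oc1cc(O)cc(O)c1 | starting material
7 | 1,3,5-tris(benzyloxy)benzene | c1c(OCc2ccccc2)cc(OCc2ccccc2)cc1OCc1ccccc1 | intermediate
8 | 2,4-dibromo-1,3,5-tris(benzyloxy)benzene | Brc1c(OCc2ccccc2)cc(OCc2ccccc2)c(Br)c1OCc1ccccc1 | intermediate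
9 | [2,4,6-tris(benzyloxy)-3-bromophenyl]lithium (formed in the flask) | [Li]c1c(OCc2ccccc2)cc(OCc2ccccc2)c(Br)c1OCc1ccccc1 | intermediate
10 | racemic [2,4,6-tris(benzyloxy)-3-bromophenyl][4,6-bis(benzyloxy)-2-methoxy-3-methylphenyl]methanol | OC(c1c(OCc2ccccc2)cc(OCc2ccccc2)c(Br)c1OCc1ccccc1)c1c(OC)c(C)c(OCc2ccccc2)cc1OCc1ccccc1 | intermediate
11 | ring B–ring C diarylmethane bromide: 1,3,5-tris(benzyloxy)-2-bromo-4-[4,6-bis(benzyloxy)-2-methoxy-3-methylbenzyl]benzene | Brc1c(OCc2ccccc2)cc(OCc2ccccc2)c(Cc2c(OCc3ccccc3)cc(OCc3ccccc3)c(C)c2OC)c1OCc1ccccc1 | intermediate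
12 | 3-bromo-1-(trimethylsilyl)prop-1-yne | C[Si](C)(C)C#CCBr | starting material
13 | aryllithium from 11, lithium in place of bromine (formed in the flask) | [Li]c1c(OCc2ccccc2)cc(OCc2ccccc2)c(Cc2c(OCc3ccccc3)cc(OCc3ccccc3)c(C)c2OC)c1OCc1ccccc1 | intermediate
14 | arylmagnesium bromide from 13 (formed in the flask) | Br[Mg]c1c(OCc2ccccc2)cc(OCc2ccccc2)c(Cc2c(OCc3ccccc3)cc(OCc3ccccc3)c(C)c2OC)c1OCc1ccccc1 | intermediate
15 | 3-aryl-1-(trimethylsilyl)prop-1-yne, aryl = ring B–ring C diarylmethane | C[Si](C)(C)C#CCc1c(OCc2ccccc2)cc(OCc2ccccc2)c(Cc2c(OCc3ccccc3)cc(OCc3ccccc3)c(C)c2OC)c1OCc1ccccc1 | intermediate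
16 | 3-arylprop-1-yne, aryl = ring B–ring C diarylmethane | C#CCc1c(OCc2ccccc2)cc(OCc2ccccc2)c(Cc2c(OCc3ccccc3)cc(OCc3ccccc3)c(C)c2OC)c1OCc1ccccc1 | intermediate
17 | lithium acetylide of 16 (formed in the flask) | [Li]C#CCc1c(OCc2ccccc2)cc(OCc2ccccc2)c(Cc2c(OCc3ccccc3)cc(OCc3ccccc3)c(C)c2OC)c1OCc1ccccc1 | intermediate
18 | lithium ynolate, LiO–C≡C–CH2–aryl (formed in the flask) | [Li]OC#CCc1c(OCc2ccccc2)cc(OCc2ccccc2)c(Cc2c(OCc3ccccc3)cc(OCc3ccccc3)c(C)c2OC)c1OCc1ccccc1 | intermediate
19 | triisopropylsiloxyalkyne on the benzyl-protected ring B–ring C diarylmethane | CC(C)[Si](OC#CCc1c(OCc2ccccc2)cc(OCc2ccccc2)c(Cc2c(OCc3ccccc3)cc(OCc3ccccc3)c(C)c2OC)c1OCc1ccccc1)(C(C)C)C(C)C | intermediate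
20 | acetone | CC(C)=O | starting material
21 | 1-methoxyprop-1-yne | COC#CC | starting material
22 | ketene (generated and consumed as formed) | C=C=O | intermediate
23 | 3-methoxy-2-methylcyclobut-2-en-1-one | COC1=C(C)C(=O)C1 | intermediate
24 | 3-methoxy-2-methylbuta-1,3-dien-1-one (vinylketene, formed in the flask) | C=C(OC)C(C)=C=O | intermediate
25 | racemic 4-(1-methoxyvinyl)-4-methyl-3-(triisopropylsiloxy)-2-(arylmethyl)cyclobut-2-enone (formed in the flask) | C=C(OC)C5(C)C(=O)C(Cc1c(OCc2ccccc2)cc(OCc2ccccc2)c(Cc2c(OCc3ccccc3)cc(OCc3ccccc3)c(C)c2OC)c1OCc1ccccc1)=C5O[Si](C(C)C)(C(C)C)C(C)C | intermediate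
26 | dienylketene with the ketene arm and the methoxyvinyl group cis on the central double bond (formed in the flask) | C=C(OC)/C(C)=C(O[Si](C(C)C)(C(C)C)C(C)C)\C(=C=O)Cc1c(OCc2ccccc2)cc(OCc2ccccc2)c(Cc2c(OCc3ccccc3)cc(OCc3ccccc3)c(C)c2OC)c1OCc1ccccc1 | intermediate
27 | 5-methoxy-4-methyl-3-(triisopropylsiloxy)-2-(arylmethyl)cyclohexa-2,4-dienone (formed in the flask) | O=C5CC(OC)=C(C)C(O[Si](C(C)C)(C(C)C)C(C)C)=C5Cc1c(OCc2ccccc2)cc(OCc2ccccc2)c(Cc2c(OCc3ccccc3)cc(OCc3ccccc3)c(C)c2OC)c1OCc1ccccc1 | intermediate
28 | trimer skeleton, ring A as C6 phenol, C2 triisopropylsilyl ether, C4 methyl ether, C5–H | COc1cc(O)c(Cc2c(OCc3ccccc3)cc(OCc3ccccc3)c(Cc3c(OCc4ccccc4)cc(OCc4ccccc4)c(C)c3OC)c2OCc2ccccc2)c(O[Si](C(C)C)(C(C)C)C(C)C)c1C | intermediate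
29 | trimer skeleton with ring A as the free C2,C6-diol (formed in the flask) | COc1cc(O)c(Cc2c(OCc3ccccc3)cc(OCc3ccccc3)c(Cc3c(OCc4ccccc4)cc(OCc4ccccc4)c(C)c3OC)c2OCc2ccccc2)c(O)c1C | intermediate
30 | heptabenzyl ether of the trimer skeleton (rings A, B and C each with one free CH) | COc1cc(OCc2ccccc2)c(Cc2c(OCc3ccccc3)cc(OCc3ccccc3)c(Cc3c(OCc4ccccc4)cc(OCc4ccccc4)c(C)c3OC)c2OCc2ccccc2)c(OCc2ccccc2)c1C | intermediate
31 | tribromide of 30 (bromine at ring A C5 and at the former CH of rings B and C) | COc1c(Br)c(OCc2ccccc2)c(Cc2c(OCc3ccccc3)c(Br)c(OCc3ccccc3)c(Cc3c(OCc4ccccc4)c(Br)c(OCc4ccccc4)c(C)c3OC)c2OCc2ccccc2)c(OCc2ccccc2)c1C | intermediate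
32 | trilithio arene from 31 (formed in the flask) | COc1c([Li])c(OCc2ccccc2)c(Cc2c(OCc3ccccc3)c([Li])c(OCc3ccccc3)c(Cc3c(OCc4ccccc4)c([Li])c(OCc4ccccc4)c(C)c3OC)c2OCc2ccccc2)c(OCc2ccccc2)c1C | intermediate
33 | tris(1-hydroxybutyl) heptabenzyl ether, mixture of diastereomers | COc1c(C(O)CCC)c(OCc2ccccc2)c(Cc2c(OCc3ccccc3)c(C(O)CCC)c(OCc3ccccc3)c(Cc3c(OCc4ccccc4)c(C(O)CCC)c(OCc4ccccc4)c(C)c3OC)c2OCc2ccccc2)c(OCc2ccccc2)c1C | intermediate
34 | tributyryl heptabenzyl ether | COc1c(C(=O)CCC)c(OCc2ccccc2)c(Cc2c(OCc3ccccc3)c(C(=O)CCC)c(OCc3ccccc3)c(Cc3c(OCc4ccccc4)c(C(=O)CCC)c(OCc4ccccc4)c(C)c3OC)c2OCc2ccccc2)c(OCc2ccccc2)c1C | intermediate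
35 | CNP0171986.0 | CCCC(=O)c1c(O)c(Cc2c(O)c(C)c(OC)c(C(=O)CCC)c2O)c(O)c(Cc2c(O)c(C(=O)CCC)c(O)c(C)c2OC)c1O | target

## Step count and risks

Total step count: 17. Longest linear sequence: 14 steps (steps 1–3, 6–10 and 12–17, from 2-methylbenzene-1,3,5-triol).

Steps most likely to fail:

Step 12. The donor-substituted cyclobutenone may open only sluggishly, and the vinylketene may be consumed by self-reaction or by O-acylation of the phenol of the product instead of adding to the hindered ynol ether. The fallback gives up the benzannulation and brings ring A in preformed, reusing the union chemistry of steps 6 and 7. It sets out from 3 and 11. Aldehyde 3 would be methylated at its non-chelated para hydroxyl (MeI, 1 equiv, K2CO3, acetone) to 2,6-dihydroxy-4-methoxy-3-methylbenzaldehyde F1. Both chelated hydroxyls would then be benzylated (BnBr, K2CO3, DMF, 70 °C) to 2,6-bis(benzyloxy)-4-methoxy-3-methylbenzaldehyde F2. Aryllithium 13 (from 11 and n-BuLi, THF, –78 °C) would be added to F2 to give the racemic triaryl carbinol F3. Ionic hydrogenation (Et3SiH, CF3CO2H, CH2Cl2) would give 30, where the route is rejoined.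

Step 15. Exchange or addition may stay incomplete at one of the three sites, or single aryllithium sites may be quenched by proton transfer (enolisation of butanal), leaving under-acylated mixtures that are hard to separate. The fallback replaces the nucleophilic arene by an electrophilic acylation. It sets out from 30, before the bromination, and treats it with butyric anhydride and catalytic Bi(OTf)3 in MeNO2/CH2Cl2 at 0 °C → rt (threefold Friedel–Crafts acylation at the only open positions). It returns at 34 and makes no new compound (F0).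

Step 10. The base may deprotonate the doubly activated CH2 next to the alkyne (propargyl–allenyl isomerisation), oxygen transfer to the acetylide may be incomplete, or the ynolate may be silylated on carbon. The fallback makes the same ynolate by ester homologation instead of acetylide oxidation. It sets out from 11. Palladium-catalysed coupling with the Reformatsky reagent BrZnCH2CO2Et (Pd(dba)2, Q-Phos, THF) would give the ethyl arylacetate F4. Kowalski homologation (CH2Br2 and lithium 2,2,6,6-tetramethylpiperidide, THF, –78 °C; then n-BuLi, warming) would pass through the dibromomethyl ketone F5 (as its enolate) to lithium ynolate 18. Silylation with i-Pr3SiOTf returns to the route at 19.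

Further compounds

F1 | step 12 | 2,6-dihydroxy-4-methoxy-3-methylbenzaldehyde | O=Cc1c(O)cc(OC)c(C)c1O
F2 | step 12 | 2,6-bis(benzyloxy)-4-methoxy-3-methylbenzaldehyde | O=Cc1c(OCc2ccccc2)cc(OC)c(C)c1OCc1ccccc1
F3 | step 12 | racemic carbinol joining ring A (2,6-bis(benzyloxy)-4-methoxy-3-methylphenyl) to ring B of the ring B–ring C diarylmethane | OC(c1c(OCc2ccccc2)cc(OC)c(C)c1OCc1ccccc1)c1c(OCc2ccccc2)cc(OCc2ccccc2)c(Cc2c(OCc3ccccc3)cc(OCc3ccccc3)c(C)c2OC)c1OCc1ccccc1
F0 | step 15 | none | none
F4 | step 10 | ethyl arylacetate on the ring B–ring C diarylmethane | CCOC(=O)Cc1c(OCc2ccccc2)cc(OCc2ccccc2)c(Cc2c(OCc3ccccc3)cc(OCc3ccccc3)c(C)c2OC)c1OCc1ccccc1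
F5 | step 10 | 1,1-dibromo-3-arylpropan-2-one on the ring B–ring C diarylmethane | BrC(Br)C(=O)Cc1c(OCc2ccccc2)cc(OCc2ccccc2)c(Cc2c(OCc3ccccc3)cc(OCc3ccccc3)c(C)c2OC)c1OCc1ccccc1
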